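I start from the coupling partner.

| setting | Thursday's | amber | red | ochre | blue |
|---|---|---|---|---|---|
| solid substrate | 1 M | 1.0 M | 1.0 M | 1.0 M | 1.0 M |
| coupling partner | 0.35 M | 0.700 M | 0.700 M | 0.700 M | 0.700 M |
| catalyst | 25 mM | 25 mM | 25 mM | 25 mM | 25 mM |
| temperature | 65 °C | 65 °C | 50 °C |  | 80 °C |
| remark | run made earlier |  |  | at 50 °C until 4.0 min, from then on at 80 °C |  |
| time |  | 12 min | 12 min | 12 min | 12 min |

Thursday's run (percent of the solid substrate charged)

| time / min | product / % | solid substrate / % |
|---|---|---|
| 0.167 | 0 | 88.3 |
| 0.500 | 2.4 | 68.2 |
| 0.833 | 7.0 | 53.1 |
| 1.33 | 14.5 | 32.7 |
| 2.00 | 23.3 | 10.2 |
| 2.50 | 28.8 | 0 |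

(each reading ± 0.5 percentage points)

- solid, in amounts per volume of the solution: solid substrate
- at the start none of the solid substrate is in solution
- what has only dissolved of solid substrate counts as not reacted
- the earlier runs do not show what temperature does; that part of a forecast is a guess

- the best flask by amount of product, in percent of the solid substrate charged; "all alike" if 1.5 percentage points covers them all (amber / red / ochre / blue / all alike)
- amount of product at the end, in percent of the solid substrate charged, amber
- amount of product at the end, in percent of the solid substrate charged, red
- amount of product at the end, in percent of the solid substrate charged, ochre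
- amount of product at the end, in percent of the solid substrate charged, blue

I assume that each product uses one coupling partner. The new flasks hold 0.700 M of it against 1.0 M of solid substrate, so the coupling partner is the limiting reagent, and I reckon a ceiling for the product:

ceiling = 70.0%

This ceiling, the partner charge over the substrate charge, is the large number. What I still have to compute is the small correction, the shortfall under it at the end.

Thursday's last two readings give me that correction. Between 2.00 min and 2.50 min the product gains 5.5 percentage points, while the partner left under Thursday's own ceiling averages 8.9 points. I treat the partner's loss as pseudo-first-order: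

rate constant = 1.23 /min

half-life of the shortfall = 0.564 min

This is a reading, and it carries the scatter of 0.5 points. Amber stands at Thursday's temperature but holds 0.700 M of coupling partner against Thursday's 0.35 M, so I do not assume that this half-life carries over to amber, and I count no halvings for amber from it.

The weak link is red, and the runs say nothing about temperature. So I don't guess a half-life for red; I ask how long it may be. Counting from the start, 6 halvings bring the ceiling down to 1.1 points, and the margin is 1.5 points. Red may therefore have

tolerated half-life = 2.00 min

which is 3.55 times Thursday's, and I assume that amber stays inside the same allowance. I take the heat in ochre and blue to shorten the half-life, which is also a guess. I commit to the ceiling for amber, ochre and blue, to at least 68.9% for red, and so to all alike.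

The forecast gives amber 69.3%, red 64.5%, ochre 69.5% and blue 69.6%, with blue best, and it says: “The temperature effect is a guess”. We part on red, which it sets 5.5 points under the ceiling.

The flasks give all alike: amber 69.9%, red 69.3%, ochre 70.0%, blue 70.0%.

    starting material + catalyst ⇌ catalyst + intermediate (K = 1.90, k = 0.670 /M/s, Ea = 49.0 kJ/mol, ΔH = −49.0 kJ/mol)
    coupling partner + catalyst + intermediate → catalyst + product (k = 1.20 /M²/s, Ea = 49.0 kJ/mol)
    solid substrate ⇌ starting material, rate k3*(cs3 - [starting material]) while solid is left; crystals form when [starting material] > cs3 (solubility = 0.650 M, k = 0.0200 /s)
    (constants at 50 °C)

By 6.00 min red's solid substrate stands at 0%, its product at 63.0%, and 91% of the coupling step's turnover lies behind it, with 10.1% of the coupling partner's charge left. The coupling then runs on with the intermediate at 20.1% at the end, where the partner's half-life of 1.9 min is shorter than the tolerated 2.00 min, and red closes 0.70 points under its ceiling of 70.0%. The neighbour of red charged with 0.17 M of coupling partner has a ceiling of 17.0% and ends with 17.0% of product.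

The runs come from a simulation with made-up constants.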